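Ring numbering: C1 alkynyl carbon, C2 vinylic CH, C3 OAc, C4 OMe, C5 OH, C6 OH. The cyclohexene ring carries its only two free ring hydroxyls on the adjacent carbons C5 and C6, cis to each other and trans to the C4 methoxy group; this vicinal diol is the handle for a reductive carbonyl–carbonyl (pinacol) ring closure.
Retrosynthesis: remove the C3 acetate; cut C5–C6 to a (Z)-enynal dialdehyde; cut C1–C6 (formyl carbon from DMF) and C1–alkyne back to a 1,1-dibromoalkene made from 2,4-O-ethylidene-D-erythrose (ring C2–C5 = erythrose C1–C4); cut the side chain at the enyne bond and at the allyl–vinyl bond.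
Forward: the erythrose-derived dibromoalkene (steps 1–6) and the side-chain enyne (steps 7–10) are joined by a trans-selective Sonogashira coupling (step 11); C6 is added by formylation (step 12), C5 is oxidised (step 13) and the single ring closes in step 14; desilylation and boronate-masked acetylation of O3 finish the synthesis.
Stereochemistry: C3 and C4 are C4 and C5 of D-glucose, carried through unchanged; C5 and C6 are set together in the ring closure (samarium-bridged cis diol, anti to the C4 methoxy group); the E alkene comes from syn hydrozirconation, and the Z enal geometry from the trans-selective coupling followed by bromine–lithium exchange with retention.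
Key step: step 14

Remark: commercial 1 is an anomeric mixture, so its anomeric centre is left undefined (it is excised in step 1); the cyclopentadienyl ligands on zirconium are drawn σ-bonded in the SMILES strings.

Step 1
Reactants: 1 4,6-O-ethylidene-D-glucopyranose
Product: 3 2,4-O-ethylidene-D-erythrose, via formate ester 2 (not isolated)
Conditions: NaIO4 (2.1 equiv), NaHCO3 (to hold pH 4–6.5), H2O, 0 °C → rt
Reagents that add atoms: none
Why: Malaprade periodate cleavage of the C1–C2 and C2–C3 glycol bonds excises C1 and C2 of glucose as formate (the O5 formate ester 2 hydrolyses in the buffered medium) and leaves C3–C6 as the erythrose, so C4 and C5 of glucose become ring C3 and C4 without being touched.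

Step 2
Reactants: 3 2,4-O-ethylidene-D-erythrose
Product: 4 (2R,4S,5R)-4-(2,2-dibromoethenyl)-2-methyl-1,3-dioxan-5-ol
Conditions: CBr4 (2 equiv), PPh3 (2 equiv), Zn (2 equiv), CH2Cl2, rt (ylide pre-formed); then 3, 0 °C → rt
Reagents that add atoms: carbon tetrabromide, BrC(Br)(Br)Br
Why: Ramirez gem-dibromoolefination (first half of a Corey–Fuchs sequence), a Wittig reaction of Ph3P=CBr2 on the aldehyde released from its hemiacetal dimer; pre-forming the ylide with Zn leaves no Ph3PBr2 that could brominate the free secondary hydroxyl.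

Step 3
Reactants: 4 (2R,4S,5R)-4-(2,2-dibromoethenyl)-2-methyl-1,3-dioxan-5-ol
Product: 5 (2R,4S,5R)-4-(2,2-dibromoethenyl)-5-methoxy-2-methyl-1,3-dioxane
Conditions: MeI (10 equiv), Ag2O (3 equiv), 4 Å molecular sieves, DMF, rt, dark
Reagents that add atoms: iodomethane, CI
Why: Purdie O-methylation places the methyl group on the only free hydroxyl (the future C4 oxygen) without forming an alkoxide, which could dehydrobrominate the 1,1-dibromoalkene.

Step 4
Reactants: 5 (2R,4S,5R)-4-(2,2-dibromoethenyl)-5-methoxy-2-methyl-1,3-dioxane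
Product: 6 (2R,3S)-5,5-dibromo-2-methoxypent-4-ene-1,3-diol
Conditions: p-TsOH·H2O (0.2 equiv), MeOH, 50 °C
Reagents that add atoms: none
Why: Acid-catalysed transacetalisation in methanol removes the ethylidene acetal as volatile 1,1-dimethoxyethane at a stage where no acid-labile group is present, and the electron-poor dibromovinyl group disfavours allylic ionisation.

Step 5
Reactants: 6 (2R,3S)-5,5-dibromo-2-methoxypent-4-ene-1,3-diol
Product: 7 (3S,4R)-1,1-dibromo-4-methoxy-5-[(triethylsilyl)oxy]pent-1-en-3-ol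
Conditions: TESCl (1.05 equiv), imidazole, CH2Cl2, −78 → −40 °C
Reagents that add atoms: chlorotriethylsilane, CC[Si](Cl)(CC)CC
Why: Kinetically selective silylation of the primary over the hindered secondary hydroxyl with one equivalent of silyl chloride at low temperature.

Step 6
Reactants: 7 (3S,4R)-1,1-dibromo-4-methoxy-5-[(triethylsilyl)oxy]pent-1-en-3-ol
Product: 8 tert-butyl{[(3S,4R)-1,1-dibromo-4-methoxy-5-[(triethylsilyl)oxy]pent-1-en-3-yl]oxy}dimethylsilane
Conditions: TBSOTf (1.3 equiv), 2,6-lutidine, CH2Cl2, −78 → 0 °C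
Reagents that add atoms: tert-butyldimethylsilyl trifluoromethanesulfonate, CC(C)(C)[Si](C)(C)OS(=O)(=O)C(F)(F)F
Why: Silyl triflate silylation of the remaining secondary allylic hydroxyl; the bulkier tert-butyldimethylsilyl group is chosen because it resists 1,4 O→C silyl migration (retro-Brook rearrangement) to the cis vinyllithium of step 12.

Step 7
Reactants: 9 2-methylbut-3-yn-2-ol
Product: 10 triethyl[(2-methylbut-3-yn-2-yl)oxy]silane
Conditions: TESOTf (1.1 equiv), 2,6-lutidine, CH2Cl2, 0 °C
Reagents that add atoms: triethylsilyl trifluoromethanesulfonate, CC[Si](CC)(CC)OS(=O)(=O)C(F)(F)F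
Why: Silyl triflate silylation of a tertiary propargylic alcohol, needed so that the hydroxyl does not consume the zirconium hydride.

Step 8
Reactants: 10 triethyl[(2-methylbut-3-yn-2-yl)oxy]silane, 11 2,3-dibromopropene
Product: 13 {[(3E)-6-bromo-2-methylhepta-3,6-dien-2-yl]oxy}triethylsilane, via vinylzirconocene 12 (not isolated)
Conditions: Cp2Zr(H)Cl (1.2 equiv), THF, rt; then 11 (1.5 equiv), CuCl (10 mol %), 0 °C → rt
Reagents that add atoms: none
Why: Syn hydrozirconation puts zirconium on the terminal carbon and fixes the E alkene, and copper-catalysed allylic substitution of the vinylzirconocene on the allylic bromide (SN2 and SN2' attack give the same product) leaves the vinylic bromide untouched.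

Step 9
Reactants: 13 {[(3E)-6-bromo-2-methylhepta-3,6-dien-2-yl]oxy}triethylsilane, 14 ethynyltrimethylsilane
Product: 15 triethyl{[(3E)-2-methyl-6-methylidene-8-(trimethylsilyl)oct-3-en-7-yn-2-yl]oxy}silane
Conditions: Pd(PPh3)4 (5 mol %), CuI (10 mol %), i-Pr2NH, THF, 45 °C
Reagents that add atoms: none
Why: Sonogashira coupling of the 2-bromoalkene with the terminal alkyne builds the cross-conjugated enyne under conditions that do not move the skipped diene into conjugation.

Step 10
Reactants: 15 triethyl{[(3E)-2-methyl-6-methylidene-8-(trimethylsilyl)oct-3-en-7-yn-2-yl]oxy}silane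
Product: 16 triethyl{[(3E)-2-methyl-6-methylideneoct-3-en-7-yn-2-yl]oxy}silane
Conditions: K2CO3 (0.2 equiv), MeOH, rt
Reagents that add atoms: none
Why: Carbonate-catalysed methanolysis cleaves only the alkynyl C–Si bond, since the hindered tertiary triethylsilyl ether is stable to these conditions.

Step 11
Reactants: 8 tert-butyl{[(3S,4R)-1,1-dibromo-4-methoxy-5-[(triethylsilyl)oxy]pent-1-en-3-yl]oxy}dimethylsilane, 16 triethyl{[(3E)-2-methyl-6-methylideneoct-3-en-7-yn-2-yl]oxy}silane
Product: 17 (2R,3S,4Z,10E)-5-bromo-3-[(tert-butyldimethylsilyl)oxy]-2-methoxy-12-methyl-8-methylidene-1,12-bis[(triethylsilyl)oxy]trideca-4,10-dien-6-yne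
Conditions: PdCl2(dppf) (5 mol %), CuI (10 mol %), i-Pr2NH, toluene, rt
Reagents that add atoms: none
Why: trans-Selective Sonogashira mono-coupling of a 1,1-dibromoalkene, in which zerovalent palladium inserts faster into the C–Br bond trans to the alkyl substituent, so the alkyne enters trans to C3 and the bromide cis to C3 is kept for the formyl group.

Step 12
Reactants: 17 (Z)-bromoenyne
Product: 19 (2Z,4S,5R)-4-[(tert-butyldimethylsilyl)oxy]-5-methoxy-2-{(5E)-7-methyl-3-methylidene-7-[(triethylsilyl)oxy]oct-5-en-1-yn-1-yl}-6-[(triethylsilyl)oxy]hex-2-enal, via vinyllithium 18 (not isolated)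
Conditions: t-BuLi (2.1 equiv), Et2O, −100 → −78 °C; DMF (5 equiv), −78 → −40 °C; H2O
Reagents that add atoms: N,N-dimethylformamide, CN(C)C=O
Why: Bromine–lithium exchange with retention of alkene geometry followed by Bouveault-type formylation with DMF puts the formyl carbon C6 cis to C3, with ether solvent and low temperature limiting isomerisation of the α-alkynyl vinyllithium.

Step 13
Reactants: 19 Z-enynal with primary triethylsilyl ether
Product: 20 (2Z,4S,5S)-4-[(tert-butyldimethylsilyl)oxy]-5-methoxy-2-{(5E)-7-methyl-3-methylidene-7-[(triethylsilyl)oxy]oct-5-en-1-yn-1-yl}hex-2-enedial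
Conditions: (COCl)2 (4 equiv), DMSO (8 equiv), CH2Cl2, −78 → −40 °C; i-Pr2NEt, −78 → −20 °C; pH 7 buffer; used at once
Reagents that add atoms: none
Why: Direct Swern oxidation of a primary triethylsilyl ether, in which the chlorosulfonium salt cleaves and oxidises only the least hindered silyl ether while the secondary and tertiary silyl ethers survive, and the hindered base at low temperature protects the epimerisable C4 centre.

Step 14
Reactants: 20 (Z)-enynal dialdehyde
Product: 21 (1S,2S,5S,6R)-5-[(tert-butyldimethylsilyl)oxy]-6-methoxy-3-{(5E)-7-methyl-3-methylidene-7-[(triethylsilyl)oxy]oct-5-en-1-yn-1-yl}cyclohex-3-ene-1,2-diol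
Conditions: SmI2 (3 equiv, 0.1 M in THF), t-BuOH (3 equiv), −78 °C, slow addition of 20 in THF; aq. NaHCO3/Na2S2O3
Reagents that add atoms: none
Why: Divalent samarium transfers one electron to the conjugated C6 aldehyde, the more easily reduced carbonyl; the ketyl carbon adds to the carbon of the samarium-bound C5 aldehyde and a second electron transfer gives the trivalent samarium diolate, protonated by t-BuOH and on work-up. The closest known reaction type is the SmI2 pinacol cyclisation of sugar-derived 1,6-dialdehydes to cis-cyclohexane-1,2-diols, and pinacol coupling of conjugated aldehydes is likewise established. The six-membered ring closes by 6-exo-trig attack of C6 on the C5 carbonyl carbon, forming the C5–C6 bond. The configuration at C6 is controlled by samarium bridging of the two oxygens, which forces the cis diol, and that at C5 by the C4 stereocentre, whose methoxy dipole is placed anti to the adjacent C5–O bond, so that the diol forms trans to the methoxy group. The step needs carbonyl–carbonyl coupling to outrun further reduction of the delocalised ketyl (which would expel the C3 silyloxy group) and intermolecular coupling: the Z alkene holds C5 within reach of C6, bonding through C2 or the alkyne terminus cannot give a ring of workable size, and slow addition of 20 to excess SmI2 at −78 °C without HMPA should keep ring closure the fastest path.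

Step 15
Reactants: 21 silylated cyclohexenediol
Product: 22 (1S,2S,3S,4S)-6-[(5E)-7-hydroxy-7-methyl-3-methylideneoct-5-en-1-yn-1-yl]-3-methoxycyclohex-5-ene-1,2,4-triol
Conditions: TBAF (3 equiv), THF, 0 °C → rt
Reagents that add atoms: none
Why: Fluoride-driven cleavage of both silyl ethers (Si–F bond formation) under non-acidic conditions spares the acid-labile tertiary allylic alcohol of the side chain.

Step 16
Reactants: 22 tetraol
Product: 25 (1S,4S,5S,6R)-4,5-dihydroxy-3-[(5E)-7-hydroxy-7-methyl-3-methylideneoct-5-en-1-yn-1-yl]-6-methoxycyclohex-2-en-1-yl acetate, via phenylboronate 23 (not isolated), via acetylated phenylboronate 24 (not isolated)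
Conditions: PhB(OH)2 (1.05 equiv), pyridine, 4 Å molecular sieves, rt; Ac2O (1.5 equiv), 0 °C → rt; MeOH quench, then pinacol (3 equiv), rt
Reagents that add atoms: acetic anhydride, CC(=O)OC(C)=O
Why: Boronate-masked regioselective acylation, in which phenylboronic acid condenses only with the cis C5/C6 diol (the C3 hydroxyl is trans-1,3 to O5), Ac2O/pyridine acetylates the one remaining secondary hydroxyl but not the tertiary one, and transesterification with pinacol frees the diol under neutral conditions.

Compound list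
1 | 4,6-O-ethylidene-D-glucopyranose ((R)-ethylidene acetal, anomeric mixture) | C[C@@H]1OC[C@H]2OC(O)[C@H](O)[C@@H](O)[C@@H]2O1 | starting material
2 | (2R,4R,5R)-4-formyl-2-methyl-1,3-dioxan-5-yl formate (3-O-formyl-2,4-O-ethylidene-D-erythrose) | C[C@@H]1OC[C@@H](OC=O)[C@H](C=O)O1 | intermediate (not isolated)
3 | (2R,4R,5R)-5-hydroxy-2-methyl-1,3-dioxane-4-carbaldehyde (2,4-O-ethylidene-D-erythrose) | C[C@@H]1OC[C@@H](O)[C@H](C=O)O1 | intermediate
4 | (2R,4S,5R)-4-(2,2-dibromoethenyl)-2-methyl-1,3-dioxan-5-ol | C[C@@H]1OC[C@@H](O)[C@H](C=C(Br)Br)O1 | intermediate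
5 | (2R,4S,5R)-4-(2,2-dibromoethenyl)-5-methoxy-2-methyl-1,3-dioxane | C[C@@H]1OC[C@@H](OC)[C@H](C=C(Br)Br)O1 | intermediate
6 | (2R,3S)-5,5-dibromo-2-methoxypent-4-ene-1,3-diol | OC[C@@H](OC)[C@H](C=C(Br)Br)O | intermediate
7 | (3S,4R)-1,1-dibromo-4-methoxy-5-[(triethylsilyl)oxy]pent-1-en-3-ol | CC[Si](CC)(CC)OC[C@@H](OC)[C@H](C=C(Br)Br)O | intermediate
8 | tert-butyl{[(3S,4R)-1,1-dibromo-4-methoxy-5-[(triethylsilyl)oxy]pent-1-en-3-yl]oxy}dimethylsilane | CC[Si](CC)(CC)OC[C@@H](OC)[C@H](C=C(Br)Br)O[Si](C)(C)C(C)(C)C | intermediate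
9 | 2-methylbut-3-yn-2-ol | CC(C)(O)C#C | starting material
10 | triethyl[(2-methylbut-3-yn-2-yl)oxy]silane | CC[Si](CC)(CC)OC(C)(C)C#C | intermediate
11 | 2,3-dibromopropene | C=C(Br)CBr | starting material
12 | chlorobis(cyclopentadienyl)[(1E)-3-methyl-3-(triethylsilyloxy)but-1-en-1-yl]zirconium (vinylzirconocene) | CC[Si](CC)(CC)OC(C)(C)/C=C/[Zr](Cl)(C1C=CC=C1)C1C=CC=C1 | intermediate (not isolated)
13 | {[(3E)-6-bromo-2-methylhepta-3,6-dien-2-yl]oxy}triethylsilane (bromodiene) | C=C(Br)C/C=C/C(C)(C)O[Si](CC)(CC)CC | intermediate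
14 | ethynyltrimethylsilane | C#C[Si](C)(C)C | starting material
15 | triethyl{[(3E)-2-methyl-6-methylidene-8-(trimethylsilyl)oct-3-en-7-yn-2-yl]oxy}silane | C[Si](C)(C)C#CC(=C)C/C=C/C(C)(C)O[Si](CC)(CC)CC | intermediate
16 | triethyl{[(3E)-2-methyl-6-methylideneoct-3-en-7-yn-2-yl]oxy}silane (side-chain enyne) | C#CC(=C)C/C=C/C(C)(C)O[Si](CC)(CC)CC | intermediate
17 | (2R,3S,4Z,10E)-5-bromo-3-[(tert-butyldimethylsilyl)oxy]-2-methoxy-12-methyl-8-methylidene-1,12-bis[(triethylsilyl)oxy]trideca-4,10-dien-6-yne ((Z)-bromoenyne; Br cis to C3) | CC[Si](CC)(CC)OC[C@@H](OC)[C@H](/C=C(Br)/C#CC(=C)C/C=C/C(C)(C)O[Si](CC)(CC)CC)O[Si](C)(C)C(C)(C)C | intermediate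
18 | vinyllithium from 17 (Li in place of Br, geometry retained) | CC[Si](CC)(CC)OC[C@@H](OC)[C@H](/C=C([Li])/C#CC(=C)C/C=C/C(C)(C)O[Si](CC)(CC)CC)O[Si](C)(C)C(C)(C)C | intermediate (not isolated)
19 | (2Z,4S,5R)-4-[(tert-butyldimethylsilyl)oxy]-5-methoxy-2-{(5E)-7-methyl-3-methylidene-7-[(triethylsilyl)oxy]oct-5-en-1-yn-1-yl}-6-[(triethylsilyl)oxy]hex-2-enal | CC[Si](CC)(CC)OC[C@@H](OC)[C@H](/C=C(C=O)/C#CC(=C)C/C=C/C(C)(C)O[Si](CC)(CC)CC)O[Si](C)(C)C(C)(C)C | intermediate
20 | (2Z,4S,5S)-4-[(tert-butyldimethylsilyl)oxy]-5-methoxy-2-{(5E)-7-methyl-3-methylidene-7-[(triethylsilyl)oxy]oct-5-en-1-yn-1-yl}hex-2-enedial (pinacol precursor) | O=C[C@@H](OC)[C@H](/C=C(C=O)/C#CC(=C)C/C=C/C(C)(C)O[Si](CC)(CC)CC)O[Si](C)(C)C(C)(C)C | intermediate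
21 | (1S,2S,5S,6R)-5-[(tert-butyldimethylsilyl)oxy]-6-methoxy-3-{(5E)-7-methyl-3-methylidene-7-[(triethylsilyl)oxy]oct-5-en-1-yn-1-yl}cyclohex-3-ene-1,2-diol (pinacol product) | C=C(C#CC1=C[C@H](O[Si](C)(C)C(C)(C)C)[C@H](OC)[C@@H](O)[C@H]1O)C/C=C/C(C)(C)O[Si](CC)(CC)CC | intermediate
22 | (1S,2S,3S,4S)-6-[(5E)-7-hydroxy-7-methyl-3-methylideneoct-5-en-1-yn-1-yl]-3-methoxycyclohex-5-ene-1,2,4-triol (tetraol) | C=C(C#CC1=C[C@H](O)[C@H](OC)[C@@H](O)[C@H]1O)C/C=C/C(C)(C)O | intermediate
23 | cyclic phenylboronate of the C5/C6 diol of 22 | C=C(C#CC1=C[C@H](O)[C@H](OC)[C@H]2OB(c3ccccc3)O[C@@H]12)C/C=C/C(C)(C)O | intermediate (not isolated)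
24 | C3 acetate of phenylboronate 23 | C=C(C#CC1=C[C@H](OC(C)=O)[C@H](OC)[C@H]2OB(c3ccccc3)O[C@@H]12)C/C=C/C(C)(C)O | intermediate (not isolated)
25 | (1S,4S,5S,6R)-4,5-dihydroxy-3-[(5E)-7-hydroxy-7-methyl-3-methylideneoct-5-en-1-yn-1-yl]-6-methoxycyclohex-2-en-1-yl acetate | C=C(C#CC1=C[C@H](OC(C)=O)[C@H](OC)[C@@H](O)[C@H]1O)C/C=C/C(C)(C)O | target

Total step count: 16.
Longest linear sequence: 12 steps (steps 1–6 and 11–16); the side-chain branch (steps 7–10) joins at step 11.

Steps most likely to fail

1. Step 14. The delocalised enynal ketyl may take up a second electron before the C5–C6 bond forms, which would lead to loss of the allylic C3 silyloxy group or to simple reduction; intermolecular coupling and erosion of facial selectivity are further risks. The extended dienyne π-system of the full side chain makes the ketyl longer-lived. Fallback: close the ring before the side chain is attached, setting out from 8 and returning at 21. Compound 8 would be coupled with 14 under the conditions of step 11 to give the trimethylsilyl-capped (Z)-bromoenyne F1. Bromine–lithium exchange (t-BuLi, Et2O, −78 °C) would give the vinyllithium F2, which DMF should convert into the silylethynyl enal F3. Direct Swern oxidation as in step 13 would give the silylethynyl dialdehyde F4, and SmI2/t-BuOH at −78 °C should close it to the silylethynyl cyclohexenediol F5. Here the ketyl is delocalised only over the enal and a capped alkyne, and the skipped diene never meets the reductant or trivalent samarium. K2CO3/MeOH would then give the ring-bound terminal alkyne F6, and Sonogashira coupling of F6 with bromodiene 13 (Pd(PPh3)4, CuI, i-Pr2NH, THF, 45 °C) should deliver 21.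

2. Step 12. The α-alkynyl vinyllithium can lose its geometry through cumulene-type delocalisation, a silyl group can migrate from O3 to carbon, or t-BuLi can add to the enyne. Fallback: introduce C6 by palladium catalysis, setting out from 17 and returning at 19. Methoxycarbonylation of 17 (Pd(PPh3)4, CO 1 atm, MeOH, Et3N, DMF, 60 °C) proceeds with retention and should give the methyl (Z)-enoate F7. Reduction with i-Bu2AlH (CH2Cl2, −78 °C) would give the allylic alcohol F8, and MnO2 (CH2Cl2, rt) should oxidise it to 19.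

3. Step 13. Under the amine base the new α-methoxy aldehyde can epimerise at C4 or eliminate the C3 silyloxy group, and discrimination between the three silyl ethers may be incomplete. Fallback: unmask and oxidise in two non-basic operations, setting out from 19 and returning at 20. HF·pyridine buffered with pyridine (THF, 0 °C) should cleave only the primary triethylsilyl ether to give the primary alcohol F9, which Dess–Martin periodinane with NaHCO3 (CH2Cl2, 0 °C) should oxidise to 20.

Further compounds
F1 | step 14 | (2R,3S,4Z)-5-bromo-3-[(tert-butyldimethylsilyl)oxy]-2-methoxy-1-[(triethylsilyl)oxy]-7-(trimethylsilyl)hept-4-en-6-yne | CC[Si](CC)(CC)OC[C@@H](OC)[C@H](/C=C(Br)/C#C[Si](C)(C)C)O[Si](C)(C)C(C)(C)C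
F2 | step 14 | vinyllithium from F1 (Li in place of Br) | CC[Si](CC)(CC)OC[C@@H](OC)[C@H](/C=C([Li])/C#C[Si](C)(C)C)O[Si](C)(C)C(C)(C)C
F3 | step 14 | (2Z,4S,5R)-4-[(tert-butyldimethylsilyl)oxy]-5-methoxy-6-[(triethylsilyl)oxy]-2-[(trimethylsilyl)ethynyl]hex-2-enal | CC[Si](CC)(CC)OC[C@@H](OC)[C@H](/C=C(C=O)/C#C[Si](C)(C)C)O[Si](C)(C)C(C)(C)C
F4 | step 14 | (2Z,4S,5S)-4-[(tert-butyldimethylsilyl)oxy]-5-methoxy-2-[(trimethylsilyl)ethynyl]hex-2-enedial | O=C[C@@H](OC)[C@H](/C=C(C=O)/C#C[Si](C)(C)C)O[Si](C)(C)C(C)(C)C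
F5 | step 14 | (1S,2S,5S,6R)-5-[(tert-butyldimethylsilyl)oxy]-6-methoxy-3-[(trimethylsilyl)ethynyl]cyclohex-3-ene-1,2-diol | C[Si](C)(C)C#CC1=C[C@H](O[Si](C)(C)C(C)(C)C)[C@H](OC)[C@@H](O)[C@H]1O
F6 | step 14 | (1S,2S,5S,6R)-5-[(tert-butyldimethylsilyl)oxy]-3-ethynyl-6-methoxycyclohex-3-ene-1,2-diol | C#CC1=C[C@H](O[Si](C)(C)C(C)(C)C)[C@H](OC)[C@@H](O)[C@H]1O
F7 | step 12 | methyl (2Z,4S,5R)-4-[(tert-butyldimethylsilyl)oxy]-5-methoxy-2-{(5E)-7-methyl-3-methylidene-7-[(triethylsilyl)oxy]oct-5-en-1-yn-1-yl}-6-[(triethylsilyl)oxy]hex-2-enoate | CC[Si](CC)(CC)OC[C@@H](OC)[C@H](/C=C(C(=O)OC)/C#CC(=C)C/C=C/C(C)(C)O[Si](CC)(CC)CC)O[Si](C)(C)C(C)(C)C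
F8 | step 12 | (2Z,4S,5R)-4-[(tert-butyldimethylsilyl)oxy]-5-methoxy-2-{(5E)-7-methyl-3-methylidene-7-[(triethylsilyl)oxy]oct-5-en-1-yn-1-yl}-6-[(triethylsilyl)oxy]hex-2-en-1-ol | CC[Si](CC)(CC)OC[C@@H](OC)[C@H](/C=C(CO)/C#CC(=C)C/C=C/C(C)(C)O[Si](CC)(CC)CC)O[Si](C)(C)C(C)(C)C
F9 | step 13 | (2Z,4S,5R)-4-[(tert-butyldimethylsilyl)oxy]-6-hydroxy-5-methoxy-2-{(5E)-7-methyl-3-methylidene-7-[(triethylsilyl)oxy]oct-5-en-1-yn-1-yl}hex-2-enal | OC[C@@H](OC)[C@H](/C=C(C=O)/C#CC(=C)C/C=C/C(C)(C)O[Si](CC)(CC)CC)O[Si](C)(C)C(C)(C)C
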